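The data stem from a simulated flask for substances that don't exist; scatter was added.

The racemization catalyst is what I look at first in this flask, where a single-handed free catalyst takes a racemate of left-handed and right-handed substrate while the gas dissolves from nothing.

common to all: left-handed substrate 27 mM; right-handed substrate 27 mM; gas 4.1 mM (held); precatalyst 2.3 mM
- teal: racemization catalyst 0.94 mM; run made earlier
- violet: racemization catalyst 2.1 mM; run made earlier
- flask: racemization catalyst 1.4 mM; time 5.0 min

| run | time / min | left-handed product / % | right-handed product / % |
|---|---|---|---|
| teal | 0.417 | 1 | 1 |
| teal | 0.833 | 5 | 3 |
| teal | 1.33 | 13 | 2 |
| teal | 2.50 | 29 | 1 |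
| teal | 5.00 | 48 | 7 |
| violet | 0.417 | 0 | 2 |
| violet | 0.833 | 6 | 0 |
| violet | 1.33 | 12 | 3 |
| violet | 2.50 | 28 | 5 |
| violet | 5.00 | 50 | 5 |

(scatter of a reading: 1.5 percentage points)

- left-handed product and right-handed product together, in percent of the left-handed substrate and right-handed substrate charged together, at 5.0 min
- excess of left-handed product over right-handed product in the product at 5.0 min
- whether the exchange between left-handed substrate and right-handed substrate keeps pace with the reaction: how far the product's excess at 5.0 min gets from its value without exchange to its value with instant exchange (above 80% keeps pace, below 20% hardly takes part, else lags behind)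

- free catalyst is single-handed; left-handed substrate and right-handed substrate are mirror images of each other, charged as a racemate, each of them at the stated concentration
- the earlier runs were read with a standard deviation of 1.5 percentage points
- at the start none of the gas is in solution
- an excess is below zero if the other one leads

The two earlier runs don't seem to go together: violet holds 2.23 times teal's racemization catalyst, yet at 5.00 min left-handed product reads 48% against 50%, a gap of 2 percentage points on a scatter of 1.5 points. So I ask what each limit demands. Adding both runs' readings at 2.50 min gives the share of one substrate's charge consumed, and I read 13.6 as the selectivity factor, the logarithm of what remains of the left-handed charge over that of what remains of the right-handed charge, a reading that stays constant while the substrates don't exchange. With instant exchange the product's excess stands at (s−1)/(s+1), or 86.3%, but teal reads 74.5% and violet 81.8%, both lower. Since left-handed product doesn't answer the dose beyond the scatter, I commit to "hardly takes part" and reckon the flask as without exchange. I choose the left-handed remainder to meet the runs' mean yield of 55.0%: at 7.33%, the factor leaves 82.6% of the right-handed charge, a yield of 55.0%, and this gives my excess for the flask, 68.3%, which I hold loosely, the right-handed readings at 2.50 min being 1% and 5% on a scatter of 1.5 points.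

The forecast gives 55%, 79% and "lags behind", parting from me on the excess and the pace, and holds that “Doubling the racemization catalyst changes little beyond the noise”.

The flask gives 55.6%, an excess of 73.8%, 5.5 points above mine, and "hardly takes part", at 8.9% of the way.

    partner + free catalyst + left-handed substrate → free catalyst + left-handed product (k = 2800 L² mol⁻² s⁻¹)
    partner + free catalyst + right-handed substrate → free catalyst + right-handed product (k = 160 L² mol⁻² s⁻¹)
    left-handed substrate + racemization catalyst ⇌ right-handed substrate + racemization catalyst, rate k3*[racemization catalyst]*[left-handed substrate] forward; the back reaction follows from the equilibrium constant (k = 4.10 L mol⁻¹ s⁻¹)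
    gas ⇌ partner, rate k4*(csat - [partner]) (kL = 0.0530 s⁻¹)
    partner + racemization catalyst → spent catalyst (k = 15.0 L mol⁻¹ s⁻¹)
    partner + precatalyst → free catalyst + spent reagent (k = 10.0 L mol⁻¹ s⁻¹)

In the flask at 5.00 min, 6.2% of the left-handed charge remains, from which the factor gives 81.5% of the right-handed charge, and 83% stands there. The neighbouring flask, the same recipe with 3.9 mM of precatalyst, reaches a yield of 61.0% at an excess of 68.6%. Its left-handed remainder of 2.3% gives, by the same factor, 75.8% of the right-handed charge, and the neighbouring flask holds 76%.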